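The data are calculated on assumed constants, noise included.

Ask first whether the way the reagent goes in changes the target at 2.0 h.

| flask | substrate | reagent | free catalyst | temperature | remark | time |
|---|---|---|---|---|---|---|
| south | 0.24 M | 0.24 M | 2.4 mM | 45 °C | run made earlier |  |
| south-east | 0.12 M | 0.24 M | 2.4 mM | 56 °C | run made earlier |  |
| west | 0.48 M | 0.24 M | 2.4 mM | 45 °C | run made earlier |  |
| summer | 0.24 M | 0.240 M (fed, over 50 min) | 2.4 mM |  | the addition at 10 °C, then warmed to 50 °C; the feed brings no volume worth counting | 2.0 h |
| spring | 0.24 M | 0.240 M (fed, over 50 min) | 2.4 mM | 50 °C | all else is in the flask from the start; the feed brings no volume worth counting | 2.0 h |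
| winter | 0.24 M | 0.240 M (in portions, 4, over 50 min) | 2.4 mM | 50 °C | first portion at the start, last at 50 min | 2.0 h |
| midnight | 0.24 M | 0.240 M | 2.4 mM | 50 °C | everything together at the start | 2.0 h |
| dusk | 0.24 M | 0.240 M (fed, over 5.0 min) | 2.4 mM | 50 °C | all else is in the flask from the start; the feed brings no volume worth counting | 2.0 h |

- which flask leads in amount of target, in percent of the substrate charged ("all alike" within 1.5 percentage points) (summer / spring / winter / midnight / dusk / all alike)
- how much target is there at the end, in percent of the substrate charged: summer
- how much target is there at the end, in percent of the substrate charged: spring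
- how much target is there at the end, in percent of the substrate charged: winter
- how much target is there at the end, in percent of the substrate charged: midnight
- how much target is there at the end, in percent of the substrate charged: dusk

- south (time / min: target / %, substrate / %): 6.00: 7, 94; 20.0: 10, 86; 30.0: 15, 76; 50.0: 24, 67; 80.0: 37, 44
- south-east (time / min: target / %, substrate / %): 20.0: 57, 25; 40.0: 64, 0; 60.0: 47, 0; 80.0: 44, 3; 90.0: 38, 0
- west (time / min: target / %, substrate / %): 20.0: 12, 91; 40.0: 7, 85; 60.0: 13, 78; 80.0: 19, 73; 90.0: 25, 69

(standard deviation of a reading: 2 percentage points)

- the numbers in the tables scatter by 2 percentage points (one standard deviation)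

Turn the question round: what must hold for the flasks to end alike within 1.5 percentage points? Start from the south-east run. Substrate reads 0% after 40.0 min, yet target falls from 64% to 38% by 90.0 min, in a flask charged with twice as much reagent as substrate. Take this, as your own guess, for reagent attacking target. On that guess, flasks should end alike if reagent stands equally high in each while target is present, so measure how much of it the reaction uses up during an addition.

South loses substrate at 1.62 mM/min, and west, with twice the substrate, at 1.51 mM/min, so in these two readings at 45 °C doubling substrate does not raise the rate. South-east gives 4.50 mM/min at 56 °C. Run the logarithm of the rate straight through temperature: that gives 2.58 mM/min at 50 °C and, extrapolated, 0.0630 mM/min at 10 °C.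

Now define the standing share: the part of the reagent charge still unused when the addition ends, which is one minus rate times addition time over c(reagent), counting one reagent per substrate. Spring gets 46.3%, and winter the same, its last portion landing at 50 min. Dusk gets 94.6%, cold summer 98.7%, and midnight has its whole charge standing from the start. Alike flasks need like shares, but spring and winter stand far lower than dusk. So commit to this: spring and winter lead, unseparated by this share, and dusk stays with midnight.

The forecast says all alike, with midnight at 52% (range 44% to 61%) and the other flasks at the same central value, holding that “spring, winter and dusk match midnight”.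

The flasks give: summer 57.1%, spring 68.9%, winter 71.1%, midnight 61.9%, dusk 62.0%; winter leads.

    substrate + free catalyst ⇌ catalyst intermediate A (K = 1.68 /M, k = 1.84 /M/s, Ea = 61.0 kJ/mol, ΔH = −73.0 kJ/mol)
    reagent + catalyst intermediate A → catalyst intermediate B (k = 34.3 /M/s, Ea = 55.0 kJ/mol)
    catalyst intermediate B ⇌ by-product + catalyst intermediate C (K = 0.240 M, k = 0.408 /s, Ea = 70.0 kJ/mol, ΔH = −14.0 kJ/mol)
    catalyst intermediate C → catalyst intermediate D (k = 0.291 /s, Ea = 91.0 kJ/mol)
    catalyst intermediate D ⇌ free catalyst + target (K = 0.550 M, k = 0.331 /s, Ea = 69.0 kJ/mol, ΔH = −2.00 kJ/mol)
    reagent + target → over-reaction product (k = 0.00174 /M/s, Ea = 67.0 kJ/mol)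
    2 catalyst intermediate C ⇌ resting dimer, settled at all times (K = 36000 /M, ΔH = −13.0 kJ/mol)
    (constants at 50 °C)

Take the step from reagent and target to over-reaction product out of winter, and its target rises from 71.1% to 97.2%, so this step is the main loss. Hold the reckoned standing share against it: spring, reckoned at 46.3%, ends with 68.9%, more than midnight's 61.9%, while dusk, reckoned at 94.6%, ends level with midnight at 62.0%. Summer, reckoned at 98.7%, holds 57.1% at 2.0 h and 61.9% after 20.0 h, level with midnight at 2.0 h.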